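## Retrosynthetic overview

1. Manumycin G ⇐ its C1 dimethyl ketal (last step: ketal hydrolysis). The lower triene is cut at C2'–C3' by a Stille coupling of a core-bound (E)-vinylstannane with the (2E,4E)-5-bromodienamide of the C5N unit.
2. Vinylstannane carbinol ⇐ 1,2-addition of (E)-Bu3SnCH=CHLi to the ketone of an epoxy quinone monoketal, anti to the oxirane (sets C4).
3. Epoxy quinone monoketal ⇐ new catalytic enantioselective nucleophilic epoxidation of the 3-acylamino quinone monoketal (sets C5 and C6).
4. Quinone monoketal ⇐ PhI(OAc)2/MeOH dearomatisation of the anilide from 2,5-dimethoxyaniline and (2E,4E,6E)-8-methylnona-2,4,6-trienoic acid (vinylogous HWE).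
5. Ring order: the six-membered carbocycle is bought as the arene and dearomatised, then the oxirane is closed on it; the cyclopentenone ring is bought as cyclopentane-1,3-dione and aminated.

Assumption: (E)-4-methylpent-2-enal, (E)-1,2-bis(tributylstannyl)ethene and glutaconaldehyde potassium salt are bought; catalyst Q of step 5 is the tert-leucine-derived iminophosphorane–urea O=C(Nc1cc(C(F)(F)F)cc(C(F)(F)F)c1)NC(C(C)(C)C)CN=P(c1ccc(OC)cc1)(c1ccc(OC)cc1)c1ccc(OC)cc1, whose configuration is not encoded in the SMILES, and the enantiomer that furnishes the (1S,6R)-epoxide is the one used.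

## Route

Step 1
Reactants: 1 (E)-4-methylpent-2-enal; 2 triethyl 4-phosphonocrotonate [ethyl (E)-4-(diethoxyphosphoryl)but-2-enoate]
Product: 3 ethyl (2E,4E,6E)-8-methylnona-2,4,6-trienoate
Conditions: LiHMDS, THF, −78 → 0 °C; aq. NH4Cl
Reagents that add atoms: none
Why: Vinylogous Horner–Wadsworth–Emmons olefination; the stabilised phosphonate anion forms the new C4=C5 bond E-selectively while the 2E and 6E bonds are carried in from 2 and 1.

Step 2
Reactants: 3 ethyl (2E,4E,6E)-8-methylnona-2,4,6-trienoate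
Product: 4 (2E,4E,6E)-8-methylnona-2,4,6-trienoic acid
Conditions: LiOH·H2O, THF/MeOH/H2O, rt; then 1 M HCl
Reagents that add atoms: lithium hydroxide, [Li+].[OH-]
Why: Ester saponification (BAc2) leaves the triene untouched at rt, and recrystallisation of the acid removes traces of Z isomers.

Step 3
Reactants: 4 (2E,4E,6E)-8-methylnona-2,4,6-trienoic acid; 5 2,5-dimethoxyaniline
Product: 7 (2E,4E,6E)-N-(2,5-dimethoxyphenyl)-8-methylnona-2,4,6-trienamide, via (2E,4E,6E)-8-methylnona-2,4,6-trienoyl chloride 6 (not isolated)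
Conditions: (COCl)2, cat. DMF, CH2Cl2, 0 °C → rt; then 5, pyridine, CH2Cl2, 0 °C → rt
Reagents that add atoms: none
Why: Vilsmeier-catalysed acid chloride formation followed by N-acylation of the electron-rich aniline (Schotten–Baumann-type amidation).

Step 4
Reactants: 7 (2E,4E,6E)-N-(2,5-dimethoxyphenyl)-8-methylnona-2,4,6-trienamide
Product: 8 (2E,4E,6E)-N-(6,6-dimethoxy-3-oxocyclohexa-1,4-dien-1-yl)-8-methylnona-2,4,6-trienamide (3-acylamino quinone monoketal)
Conditions: PhI(OAc)2, MeOH, 0 °C → rt; aq. NaHCO3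
Reagents that add atoms: methanol, CO; water, O
Why: Hypervalent-iodine oxidative dearomatisation: two-electron oxidation of the anilide, methanol capture at the ring carbon ipso to the ortho-methoxy group, and hydrolysis of the remaining methyl enol ether on work-up give the ketal next to the amide-bearing carbon; the electron-poor trienamide is inert to PhI(OAc)2.

Step 5
Reactants: 8 (2E,4E,6E)-N-(6,6-dimethoxy-3-oxocyclohexa-1,4-dien-1-yl)-8-methylnona-2,4,6-trienamide
Product: 9 (2E,4E,6E)-N-[(1S,6R)-2,2-dimethoxy-5-oxo-7-oxabicyclo[4.1.0]hept-3-en-3-yl]-8-methylnona-2,4,6-trienamide (epoxy quinone monoketal)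
Conditions: catalyst Q (10 mol%, the enantiomer that gives the (1S,6R) product), cumene hydroperoxide (1.3 equiv), toluene, 4 Å MS, −30 °C
Reagents that add atoms: cumene hydroperoxide, CC(C)(OO)c1ccccc1
Why: Proposed new method: a bifunctional iminophosphorane-catalysed enantioselective Weitz–Scheffer epoxidation, in which the superbasic P=N site deprotonates cumene hydroperoxide to a tight chiral aminophosphonium cumylperoxide ion pair while the urea N–H pair clamps the ketone oxygen of 8 (LUMO lowering) so that the tert-butyl wall leaves one face of the unsubstituted C4=C5 enone open; the peroxide adds to the β-carbon next to the ketal and the urea-bound enolate closes the oxirane with loss of cumyl oxide (reprotonated by the phosphonium, turning the catalyst over), which sets both epoxide stereocentres as (1S,6R); the acidic vinylogous-imide N–H only parks the catalyst reversibly as an unreactive amidate ion pair, the β-amido enone and the trienamide are too electron-rich to compete, and the closest known reactions are iminophosphorane-catalysed sulfa- and oxa-Michael additions and the cinchona phase-transfer epoxidation of enones and quinone monoketals.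

Step 6
Reactants: 9 (2E,4E,6E)-N-[(1S,6R)-2,2-dimethoxy-5-oxo-7-oxabicyclo[4.1.0]hept-3-en-3-yl]-8-methylnona-2,4,6-trienamide; 10 (E)-1,2-bis(tributylstannyl)ethene
Product: 12 (2E,4E,6E)-N-{(1S,5R,6R)-5-hydroxy-2,2-dimethoxy-5-[(E)-2-(tributylstannyl)ethenyl]-7-oxabicyclo[4.1.0]hept-3-en-3-yl}-8-methylnona-2,4,6-trienamide (OH cis to the oxirane oxygen), via (E)-2-(tributylstannyl)ethenyllithium 11 (not isolated)
Conditions: 10 (2.6 equiv), n-BuLi (2.5 equiv), THF, −78 °C, 1 h; then 9, −78 °C; aq. NH4Cl
Reagents that add atoms: none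
Why: Sn–Li exchange followed by 1,2-addition of the alkenyllithium to the ketone: the first equivalent deprotonates the amide N–H (which also shields the trienamide), the second adds to the carbonyl from the face anti to the oxirane oxygen (steric and electrostatic control by the cis-fused epoxide), so the tertiary OH ends up syn to the epoxide; the descriptor is 5R only because tin raises the CIP rank of the vinyl group, the spatial sense being that of C4 (S) of the target.

Step 7
Reactants: 13 cyclopentane-1,3-dione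
Product: 14 2-(hydroxyimino)cyclopentane-1,3-dione
Conditions: NaNO2, aq. HCl, 0 °C
Reagents that add atoms: sodium nitrite, [Na+].[O-]N=O
Why: C-nitrosation of the doubly activated C2 position of the 1,3-dione and tautomerisation to the oxime.

Step 8
Reactants: 14 2-(hydroxyimino)cyclopentane-1,3-dione
Product: 15 2-amino-3-hydroxycyclopent-2-en-1-one hydrochloride
Conditions: H2 (1 atm), 10% Pd/C, HCl, EtOH, rt
Reagents that add atoms: hydrogen chloride, Cl
Why: Catalytic hydrogenation of the oxime to the primary amine, trapped as the hydrochloride to prevent self-condensation; the product rests as the enol tautomer.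

Step 9
Reactants: 16 glutaconaldehyde potassium salt [potassium (1E,3E)-5-oxopenta-1,3-dien-1-olate]
Product: 17 (2E,4E)-5-bromopenta-2,4-dienal
Conditions: PPh3, Br2, CH2Cl2, 0 °C; then 16, 0 °C → rt
Reagents that add atoms: bromine, BrBr (delivered as Ph3PBr2)
Why: Appel-type deoxybromination of the dienolate: O-phosphonium formation, then addition–elimination by bromide, gives the thermodynamically favoured E,E-bromodienal.

Step 10
Reactants: 17 (2E,4E)-5-bromopenta-2,4-dienal
Product: 18 (2E,4E)-5-bromopenta-2,4-dienoic acid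
Conditions: NaClO2, NaH2PO4, 2-methylbut-2-ene, t-BuOH/H2O, 0 °C → rt
Reagents that add atoms: sodium chlorite, [Na+].[O-]Cl=O
Why: Pinnick oxidation converts the enal to the acid without touching the diene or the vinyl bromide, because the HOCl by-product is scavenged by the alkene.

Step 11
Reactants: 18 (2E,4E)-5-bromopenta-2,4-dienoic acid; 15 2-amino-3-hydroxycyclopent-2-en-1-one hydrochloride
Product: 20 (2E,4E)-5-bromo-N-(2-hydroxy-5-oxocyclopent-1-en-1-yl)penta-2,4-dienamide, via (2E,4E)-5-bromopenta-2,4-dienoyl chloride 19 (not isolated)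
Conditions: (COCl)2, cat. DMF, CH2Cl2, 0 °C → rt; then 15, Et3N, THF, 0 °C → rt; dilute HCl work-up
Reagents that add atoms: none
Why: Acid chloride formation and N-acylation; with Et3N the enolic OH is present as a delocalised vinylogous carboxylate, so the amine nitrogen is the acylated site (Schotten–Baumann logic).

Step 12
Reactants: 12 (2E,4E,6E)-N-{(1S,5R,6R)-5-hydroxy-2,2-dimethoxy-5-[(E)-2-(tributylstannyl)ethenyl]-7-oxabicyclo[4.1.0]hept-3-en-3-yl}-8-methylnona-2,4,6-trienamide; 20 (2E,4E)-5-bromo-N-(2-hydroxy-5-oxocyclopent-1-en-1-yl)penta-2,4-dienamide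
Product: 21 (2E,4E,6E)-N-[(1S,5S,6R)-5-hydroxy-5-{(1E,3E,5E)-7-[(2-hydroxy-5-oxocyclopent-1-en-1-yl)amino]-7-oxohepta-1,3,5-trien-1-yl}-2,2-dimethoxy-7-oxabicyclo[4.1.0]hept-3-en-3-yl]-8-methylnona-2,4,6-trienamide (manumycin G dimethyl ketal)
Conditions: PdCl2(MeCN)2 (5 mol%), DMF, rt, dark
Reagents that add atoms: none
Why: Stille cross-coupling forms the C2'–C3' bond with retention of both alkene geometries (all-E triene) under neutral conditions that tolerate the free OH, N–H, enol, epoxide and ketal.

Step 13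
Reactants: 21 manumycin G dimethyl ketal
Product: 22 Manumycin G, (2E,4E,6E)-N-[(1S,5S,6R)-5-hydroxy-5-{(1E,3E,5E)-7-[(2-hydroxy-5-oxocyclopent-1-en-1-yl)amino]-7-oxohepta-1,3,5-trien-1-yl}-2-oxo-7-oxabicyclo[4.1.0]hept-3-en-3-yl]-8-methylnona-2,4,6-trienamide (4S,5R,6S in cyclohexenone numbering)
Conditions: montmorillonite K10, wet CH2Cl2, rt
Reagents that add atoms: water, O
Why: Mild heterogeneous acid-catalysed hydrolysis of the dimethyl ketal unveils the enone carbonyl without ionising the tertiary allylic alcohol or opening the epoxide; no stereocentre is touched.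

## Compound list

1 | (E)-4-methylpent-2-enal | CC(C)/C=C/C=O | starting material
2 | triethyl 4-phosphonocrotonate | CCOC(=O)/C=C/CP(=O)(OCC)OCC | starting material
3 | ethyl (2E,4E,6E)-8-methylnona-2,4,6-trienoate | CC(C)/C=C/C=C/C=C/C(=O)OCC | intermediate
4 | (2E,4E,6E)-8-methylnona-2,4,6-trienoic acid | CC(C)/C=C/C=C/C=C/C(=O)O | intermediate
5 | 2,5-dimethoxyaniline | COc1ccc(OC)c(N)c1 | starting material
6 | (2E,4E,6E)-8-methylnona-2,4,6-trienoyl chloride | CC(C)/C=C/C=C/C=C/C(=O)Cl | intermediate
7 | (2E,4E,6E)-N-(2,5-dimethoxyphenyl)-8-methylnona-2,4,6-trienamide | CC(C)/C=C/C=C/C=C/C(=O)Nc1cc(OC)ccc1OC | intermediate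
8 | (2E,4E,6E)-N-(6,6-dimethoxy-3-oxocyclohexa-1,4-dien-1-yl)-8-methylnona-2,4,6-trienamide | CC(C)/C=C/C=C/C=C/C(=O)NC1=CC(=O)C=CC1(OC)OC | intermediate
9 | (2E,4E,6E)-N-[(1S,6R)-2,2-dimethoxy-5-oxo-7-oxabicyclo[4.1.0]hept-3-en-3-yl]-8-methylnona-2,4,6-trienamide | CC(C)/C=C/C=C/C=C/C(=O)NC1=CC(=O)[C@@H]2O[C@@H]2C1(OC)OC | intermediate
10 | (E)-1,2-bis(tributylstannyl)ethene | CCCC[Sn](CCCC)(CCCC)/C=C/[Sn](CCCC)(CCCC)CCCC | starting material
11 | (E)-2-(tributylstannyl)ethenyllithium | [Li]/C=C/[Sn](CCCC)(CCCC)CCCC | intermediate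
12 | (2E,4E,6E)-N-{(1S,5R,6R)-5-hydroxy-2,2-dimethoxy-5-[(E)-2-(tributylstannyl)ethenyl]-7-oxabicyclo[4.1.0]hept-3-en-3-yl}-8-methylnona-2,4,6-trienamide | CC(C)/C=C/C=C/C=C/C(=O)NC1=C[C@@](O)(/C=C/[Sn](CCCC)(CCCC)CCCC)[C@@H]2O[C@@H]2C1(OC)OC | intermediate
13 | cyclopentane-1,3-dione | O=C1CCC(=O)C1 | starting material
14 | 2-(hydroxyimino)cyclopentane-1,3-dione | O=C1CCC(=O)C1=NO | intermediate
15 | 2-amino-3-hydroxycyclopent-2-en-1-one hydrochloride | Cl.NC1=C(O)CCC1=O | intermediate
16 | glutaconaldehyde potassium salt | [K+].[O-]/C=C/C=C/C=O | starting material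
17 | (2E,4E)-5-bromopenta-2,4-dienal | Br/C=C/C=C/C=O | intermediate
18 | (2E,4E)-5-bromopenta-2,4-dienoic acid | Br/C=C/C=C/C(=O)O | intermediate
19 | (2E,4E)-5-bromopenta-2,4-dienoyl chloride | Br/C=C/C=C/C(=O)Cl | intermediate
20 | (2E,4E)-5-bromo-N-(2-hydroxy-5-oxocyclopent-1-en-1-yl)penta-2,4-dienamide | Br/C=C/C=C/C(=O)NC1=C(O)CCC1=O | intermediate
21 | manumycin G dimethyl ketal, (1S,5S,6R) core | CC(C)/C=C/C=C/C=C/C(=O)NC1=C[C@@](O)(/C=C/C=C/C=C/C(=O)NC2=C(O)CCC2=O)[C@@H]2O[C@@H]2C1(OC)OC | intermediate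
22 | Manumycin G | CC(C)/C=C/C=C/C=C/C(=O)NC1=C[C@@](O)(/C=C/C=C/C=C/C(=O)NC2=C(O)CCC2=O)[C@@H]2O[C@@H]2C1=O | target

## Step count and risks

Total step count: 13. Longest linear sequence: 8 steps (steps 1, 2, 3, 4, 5, 6, 12, 13).

The three steps most likely to fail:

Step 5 (the proposed new epoxidation). The level of enantioselectivity is unproven, the acidic N–H may hold the catalyst as its amidate, and the iminophosphorane may degrade. The fallback uses known chemistry and sets out from 8: a racemic Weitz–Scheffer epoxidation with 30% H2O2 and K2CO3 in THF/H2O at 0 °C gives the racemate, that is 9 together with its enantiomer (2E,4E,6E)-N-[(1R,6S)-2,2-dimethoxy-5-oxo-7-oxabicyclo[4.1.0]hept-3-en-3-yl]-8-methylnona-2,4,6-trienamide F1. The two are separated by preparative chiral SFC on an amylose carbamate phase, and the route is rejoined at 9. This replaces asymmetric catalysis by resolution.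

Step 6 (alkenyllithium addition). The excess basic, bulky stannylvinyllithium may give incomplete conversion, attack the trienamide or epoxide, or add with imperfect facial control. The fallback sets out from 9: ethynylmagnesium bromide with CeCl3 (THF, −78 °C) adds the small, weakly basic acetylide anti to the oxirane to give (2E,4E,6E)-N-[(1S,5R,6R)-5-ethynyl-5-hydroxy-2,2-dimethoxy-7-oxabicyclo[4.1.0]hept-3-en-3-yl]-8-methylnona-2,4,6-trienamide F2. Pd-catalysed syn-hydrostannation (Bu3SnH, PdCl2(PPh3)2, THF, 0 °C) then places tin on the terminal carbon of the hindered tertiary propargylic alcohol, and the route comes back at 12.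

Step 12 (Stille coupling with the C5N bromodienamide). The chelating, acidic enol-dione amide 20 may poison palladium, dissolve poorly or protodestannylate 12. The fallback sets out from 12 and changes the bond order: Stille coupling with the simpler free acid 18 (as its iPr2NEt salt, Pd2(dba)3/AsPh3, NMP, rt) gives (2E,4E,6E)-7-{(1R,2S,6S)-2-hydroxy-5,5-dimethoxy-4-[(2E,4E,6E)-8-methylnona-2,4,6-trienoylamino]-7-oxabicyclo[4.1.0]hept-3-en-2-yl}hepta-2,4,6-trienoic acid F3. This is then condensed with 15 (EDC·HCl, HOBt, iPr2NEt, DMF, 0 °C), and the route comes back at 21.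

Further compounds
F1 | step 5 | (2E,4E,6E)-N-[(1R,6S)-2,2-dimethoxy-5-oxo-7-oxabicyclo[4.1.0]hept-3-en-3-yl]-8-methylnona-2,4,6-trienamide | CC(C)/C=C/C=C/C=C/C(=O)NC1=CC(=O)[C@H]2O[C@H]2C1(OC)OC
F2 | step 6 | (2E,4E,6E)-N-[(1S,5R,6R)-5-ethynyl-5-hydroxy-2,2-dimethoxy-7-oxabicyclo[4.1.0]hept-3-en-3-yl]-8-methylnona-2,4,6-trienamide | CC(C)/C=C/C=C/C=C/C(=O)NC1=C[C@@](O)(C#C)[C@@H]2O[C@@H]2C1(OC)OC
F3 | step 12 | (2E,4E,6E)-7-{(1R,2S,6S)-2-hydroxy-5,5-dimethoxy-4-[(2E,4E,6E)-8-methylnona-2,4,6-trienoylamino]-7-oxabicyclo[4.1.0]hept-3-en-2-yl}hepta-2,4,6-trienoic acid | CC(C)/C=C/C=C/C=C/C(=O)NC1=C[C@@](O)(/C=C/C=C/C=C/C(=O)O)[C@@H]2O[C@@H]2C1(OC)OC
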